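**Retrosynthetic overview**
- Ring C is the only ring to be built and is closed last. The O1–C2 aryl ether is cut back to the primary alcohol of an acyclic (S)-2,3-dihydroxy-1,2-diarylpropan-1-one and one of the two interchangeable ortho phenols of ring A (Mitsunobu).
- The strategy rests on C3 of ring C, a fully substituted carbon holding the 3-OH, C1' of ring B, the C4 carbonyl carbon and the C2 methylene. This is an aryl(acyl)carbene carbon that has taken up H2O and CH2O, so C3–O and C2–C3 are cut together to an α-aryl-α-diazoketone, water and formaldehyde.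
- The diazoketone comes by diazo transfer from the deoxybenzoin. Its C4–C4a bond is cut to the aryllithium of bis-MOM 5-methoxyresorcinol and the ring-B arylacetic Weinreb amide.
- The amide comes from 2,4-dihydroxybenzaldehyde by C3' prenylation, 4'-O-MOM/2'-O-Me differentiation and a one-carbon homologation (TosMIC, hydrolysis, amidation).
- Rings A and B are bought and ring C is formed in the last step. The single stereocentre (C3, S) is set in the three-component step and is not touched afterwards.

Key step: step 10

Abbreviations: prenyl = 3-methylbut-2-en-1-yl; MOM = methoxymethyl.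
Assumption: the face preference of the chiral phosphoric acid cannot be derived from a close model, so the (R)-acid is written and its mirror image is taken if a first run leads to the (R)-diol; the configuration is to be checked by ECD or by X-ray analysis of a crystalline derivative.

Step 1
Reactants: 1 2,4-dihydroxybenzaldehyde; 2 prenyl bromide (1-bromo-3-methylbut-2-ene)
Product: 3 2,4-dihydroxy-3-prenylbenzaldehyde
Conditions: KOH, H2O, 0 °C → rt
Reagents that add atoms: none
Why: Phenoxide C-alkylation (direct nuclear prenylation): in water the phenoxide oxygens are shielded by hydrogen bonding and C3, ortho to both oxygens, is the most nucleophilic ring carbon, so the 3-prenyl aldehyde should be the main C-alkylation product and is freed from O-prenyl and 5-prenyl material by chromatography.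

Step 2
Reactants: 3 2,4-dihydroxy-3-prenylbenzaldehyde
Product: 4 2-hydroxy-4-(methoxymethoxy)-3-prenylbenzaldehyde
Conditions: MOMCl (1.05 equiv), K2CO3, acetone, 0 °C → rt
Reagents that add atoms: chloromethyl methyl ether (MOMCl), COCCl
Why: Williamson-type O-alkylation with a chloromethyl ether: the 2-OH is locked in a hydrogen bond to the formyl oxygen and is the weaker acid, so one equivalent of MOMCl with a weak base should cap only the 4-OH.

Step 3
Reactants: 4 2-hydroxy-4-(methoxymethoxy)-3-prenylbenzaldehyde
Product: 5 2-methoxy-4-(methoxymethoxy)-3-prenylbenzaldehyde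
Conditions: MeI, K2CO3, DMF, rt → 40 °C
Reagents that add atoms: iodomethane, CI
Why: Williamson O-methylation of the only acidic site left; the dipolar solvent breaks the chelate, and neither the MOM ether nor the prenyl group reacts with MeI and carbonate.

Step 4
Reactants: 5 2-methoxy-4-(methoxymethoxy)-3-prenylbenzaldehyde
Product: 7 2-[2-methoxy-4-(methoxymethoxy)-3-prenylphenyl]acetonitrile, via vinylformamide adduct 6 (not isolated)
Conditions: TosMIC, t-BuOK, DME, −35 °C; then MeOH, reflux
Reagents that add atoms: p-toluenesulfonylmethyl isocyanide (TosMIC), [C-]#[N+]CS(=O)(=O)c1ccc(C)cc1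
Why: Van Leusen reductive cyanation in its low-temperature aldehyde variant: the TosMIC anion adds to the formyl group, the oxazoline opens to 6, and methoxide then strips the formyl group and the sulfinate to leave the nitrile with one more carbon, all under basic conditions that the MOM ether and the prenyl group tolerate.

Step 5
Reactants: 7 2-[2-methoxy-4-(methoxymethoxy)-3-prenylphenyl]acetonitrile
Product: 8 2-[2-methoxy-4-(methoxymethoxy)-3-prenylphenyl]acetic acid
Conditions: KOH, EtOH–H2O, reflux; then 1 M HCl to pH 4, 0 °C
Reagents that add atoms: potassium hydroxide, [K+].[OH-]; water, O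
Why: Alkaline nitrile hydrolysis through the primary amide; acetal and alkene are inert to hydroxide, and the cold acidification stops at pH 4 so that the MOM ether is kept.

Step 6
Reactants: 8 2-[2-methoxy-4-(methoxymethoxy)-3-prenylphenyl]acetic acid
Product: 10 N-methoxy-N-methyl-2-[2-methoxy-4-(methoxymethoxy)-3-prenylphenyl]acetamide, via acyl imidazolide 9 (not isolated)
Conditions: CDI, CH2Cl2, rt; then MeNH(OMe)·HCl, rt
Reagents that add atoms: N,O-dimethylhydroxylamine hydrochloride, CNOC.Cl
Why: Amide coupling by CDI activation: the acyl imidazolide 9 is attacked by N,O-dimethylhydroxylamine under near-neutral conditions that leave all other groups untouched.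

Step 7
Reactants: 11 5-methoxyresorcinol
Product: 12 1-methoxy-3,5-bis(methoxymethoxy)benzene
Conditions: NaH, MOMCl (2.4 equiv each), DMF, 0 °C → rt
Reagents that add atoms: chloromethyl methyl ether (MOMCl), COCCl
Why: Double Williamson-type O-alkylation of the bis-phenoxide; the two hydroxyl groups are equivalent, so no selectivity is needed.

Step 8
Reactants: 12 1-methoxy-3,5-bis(methoxymethoxy)benzene; 10 N-methoxy-N-methyl-2-[2-methoxy-4-(methoxymethoxy)-3-prenylphenyl]acetamide
Product: 15 1-[4-methoxy-2,6-bis(methoxymethoxy)phenyl]-2-[2-methoxy-4-(methoxymethoxy)-3-prenylphenyl]ethan-1-one, via aryllithium 13 (not isolated), via lithium hemiaminal adduct 14 (not isolated)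
Conditions: 12 (1.7 equiv), n-BuLi (1.6 equiv), THF, 0 °C; then 10, −78 → 0 °C; aq NH4Cl
Reagents that add atoms: none
Why: Directed ortho-metalation followed by Weinreb ketone synthesis: the position between the two chelating OMOM groups is lithiated in preference to the two OMe/OMOM-flanked positions, the chelated adduct 14 holds until the quench and so excludes over-addition, and excess aryllithium at low temperature keeps enolisation of 10 down.

Step 9
Reactants: 15 1-[4-methoxy-2,6-bis(methoxymethoxy)phenyl]-2-[2-methoxy-4-(methoxymethoxy)-3-prenylphenyl]ethan-1-one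
Product: 16 2-diazo-1-[4-methoxy-2,6-bis(methoxymethoxy)phenyl]-2-[2-methoxy-4-(methoxymethoxy)-3-prenylphenyl]ethan-1-one
Conditions: p-ABSA, DBU, MeCN, 0 °C → rt
Reagents that add atoms: 4-acetamidobenzenesulfonyl azide (p-ABSA), CC(=O)Nc1ccc(cc1)S(=O)(=O)N=[N+]=[N-]
Why: Regitz diazo transfer: DBU enolises the benzyl ketone, whose CH2 is activated by both the carbonyl and the aryl group, and the enolate takes N2 from the sulfonyl azide, as is usual for benzyl ketones.

Step 10
Reactants: 16 2-diazo-1-[4-methoxy-2,6-bis(methoxymethoxy)phenyl]-2-[2-methoxy-4-(methoxymethoxy)-3-prenylphenyl]ethan-1-one; 17 formaldehyde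
Product: 19 (S)-2,3-dihydroxy-1-[4-methoxy-2,6-bis(methoxymethoxy)phenyl]-2-[2-methoxy-4-(methoxymethoxy)-3-prenylphenyl]propan-1-one, via enediol 18 (not isolated)
Conditions: Rh2(OAc)4 (2 mol %), (R)-TRIP (10 mol %), 17 (5 equiv, fresh methanol-free aqueous solution from paraformaldehyde, which also brings the water), CH2Cl2, 0 °C, 16 added by syringe pump over 2 h
Reagents that add atoms: water, O
Why: Proposed new method: Rh2(OAc)4 expels N2 from 16 to give a donor–acceptor rhodium carbenoid at C3, water adds to it to form the oxonium ylide (C3–O bond), and proton transfer gives enediol 18, which attacks phosphoric-acid-bound formaldehyde through C3 (C2–C3 bond) before it can tautomerise to the benzoin. The closest known reaction type is the Rh(II)/chiral phosphoric acid co-catalysed three-component trapping of oxonium ylides or their enols (diazo carbonyl compound, water or alcohol, and an imine, formaldimine equivalent or activated carbonyl compound), together with the racemic water/formaldehyde trapping of cyclic diazoamides; an enantioselective run with water, formaldehyde and a diaryl diazoketone has not been described. No ring is closed in this step. The single new stereocentre C3 is set by the catalyst alone: the P=O oxygen holds an enediol O–H and the P–OH holds formaldehyde, so that the 3,3'-aryl walls leave open only the face that leads to (S). The step needs (i) aldol trapping faster than the 1,2-proton shift, helped by the excess of the smallest possible electrophile, its acid activation and the slow addition of 16, (ii) attack through C3 and not C4 of the enediol, secured by the two ortho OMOM groups of ring A that bury C4, and (iii) capture by water ahead of attack by a flanking acetal oxygen or C–H insertion, secured by the low nucleophilicity of acyl-conjugated aryl ether oxygens and the excess of water, while the MOM caps rule out phenol O–H insertion and the meta-placed prenyl group cannot reach the carbenoid. Methanol-free formaldehyde is required, since the methanol of commercial formalin would compete with water and leave OMe at C3.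

Step 11
Reactants: 19 (S)-2,3-dihydroxy-1-[4-methoxy-2,6-bis(methoxymethoxy)phenyl]-2-[2-methoxy-4-(methoxymethoxy)-3-prenylphenyl]propan-1-one
Product: 20 (S)-1-(2,6-dihydroxy-4-methoxyphenyl)-2,3-dihydroxy-2-(4-hydroxy-2-methoxy-3-prenylphenyl)propan-1-one
Conditions: HCl (ca. 1 M) in MeOH–THF, 0 °C → rt; NaHCO3 quench at full conversion
Reagents that add atoms: none
Why: Acid-catalysed acetal exchange with methanol, the usual release of prenylated polyphenols from MOM ethers: dilute acid at or below room temperature should cleave the aryl acetals faster than it protonates the trisubstituted alkene or ionises the C3 carbinol, whose cation is destabilised by the adjacent carbonyl group, so that C3 keeps its configuration.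

Step 12
Reactants: 20 (S)-1-(2,6-dihydroxy-4-methoxyphenyl)-2,3-dihydroxy-2-(4-hydroxy-2-methoxy-3-prenylphenyl)propan-1-one
Product: 21 (3S)-3,5-dihydroxy-3-(4-hydroxy-2-methoxy-3-prenylphenyl)-7-methoxychroman-4-one
Conditions: PPh3, DIAD, THF (0.01 M), 0 °C → rt
Reagents that add atoms: none
Why: Intramolecular Mitsunobu etherification (6-exo-tet closure of ring C, O1–C2): only the primary alcohol is activated, the acyl-acidified ring-A phenol is the one ionised and the only nucleophile within reach, either ortho phenol gives the same product, and C3 takes no part, so that its (S) configuration is kept.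

**Compound list**
1 | 2,4-dihydroxybenzaldehyde | O=Cc1ccc(O)cc1O | starting material
2 | prenyl bromide | CC(C)=CCBr | starting material
3 | 2,4-dihydroxy-3-prenylbenzaldehyde | O=Cc1ccc(O)c(CC=C(C)C)c1O | intermediate
4 | 2-hydroxy-4-(methoxymethoxy)-3-prenylbenzaldehyde | O=Cc1ccc(OCOC)c(CC=C(C)C)c1O | intermediate
5 | 2-methoxy-4-(methoxymethoxy)-3-prenylbenzaldehyde | O=Cc1ccc(OCOC)c(CC=C(C)C)c1OC | intermediate
6 | N-{2-[2-methoxy-4-(methoxymethoxy)-3-prenylphenyl]-1-tosylvinyl}formamide (alkene geometry not defined) | O=CNC(=Cc1ccc(OCOC)c(CC=C(C)C)c1OC)S(=O)(=O)c1ccc(C)cc1 | intermediate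
7 | 2-[2-methoxy-4-(methoxymethoxy)-3-prenylphenyl]acetonitrile | N#CCc1ccc(OCOC)c(CC=C(C)C)c1OC | intermediate
8 | 2-[2-methoxy-4-(methoxymethoxy)-3-prenylphenyl]acetic acid | OC(=O)Cc1ccc(OCOC)c(CC=C(C)C)c1OC | intermediate
9 | 1-(imidazol-1-yl)-2-[2-methoxy-4-(methoxymethoxy)-3-prenylphenyl]ethan-1-one | O=C(Cc1ccc(OCOC)c(CC=C(C)C)c1OC)n1ccnc1 | intermediate
10 | N-methoxy-N-methyl-2-[2-methoxy-4-(methoxymethoxy)-3-prenylphenyl]acetamide | CON(C)C(=O)Cc1ccc(OCOC)c(CC=C(C)C)c1OC | intermediate
11 | 5-methoxyresorcinol | COc1cc(O)cc(O)c1 | starting material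
12 | 1-methoxy-3,5-bis(methoxymethoxy)benzene | COCOc1cc(OC)cc(OCOC)c1 | intermediate
13 | [4-methoxy-2,6-bis(methoxymethoxy)phenyl]lithium | [Li]c1c(OCOC)cc(OC)cc1OCOC | intermediate
14 | lithium alkoxide of the tetrahedral adduct of 13 and 10 (racemic) | [Li]OC(Cc1ccc(OCOC)c(CC=C(C)C)c1OC)(N(C)OC)c1c(OCOC)cc(OC)cc1OCOC | intermediate
15 | 1-[4-methoxy-2,6-bis(methoxymethoxy)phenyl]-2-[2-methoxy-4-(methoxymethoxy)-3-prenylphenyl]ethan-1-one | COCOc1cc(OC)cc(OCOC)c1C(=O)Cc1ccc(OCOC)c(CC=C(C)C)c1OC | intermediate
16 | 2-diazo-1-[4-methoxy-2,6-bis(methoxymethoxy)phenyl]-2-[2-methoxy-4-(methoxymethoxy)-3-prenylphenyl]ethan-1-one | COCOc1cc(OC)cc(OCOC)c1C(=O)C(=[N+]=[N-])c1ccc(OCOC)c(CC=C(C)C)c1OC | intermediate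
17 | formaldehyde (from commercial paraformaldehyde, methanol-free) | C=O | starting material
18 | 1-[4-methoxy-2,6-bis(methoxymethoxy)phenyl]-2-[2-methoxy-4-(methoxymethoxy)-3-prenylphenyl]ethene-1,2-diol (geometry not defined) | OC(=C(O)c1ccc(OCOC)c(CC=C(C)C)c1OC)c1c(OCOC)cc(OC)cc1OCOC | intermediate
19 | (S)-2,3-dihydroxy-1-[4-methoxy-2,6-bis(methoxymethoxy)phenyl]-2-[2-methoxy-4-(methoxymethoxy)-3-prenylphenyl]propan-1-one | OC[C@@](O)(c1ccc(OCOC)c(CC=C(C)C)c1OC)C(=O)c1c(OCOC)cc(OC)cc1OCOC | intermediate
20 | (S)-1-(2,6-dihydroxy-4-methoxyphenyl)-2,3-dihydroxy-2-(4-hydroxy-2-methoxy-3-prenylphenyl)propan-1-one | OC[C@@](O)(c1ccc(O)c(CC=C(C)C)c1OC)C(=O)c1c(O)cc(OC)cc1O | intermediate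
21 | (3S)-3,5-dihydroxy-3-(4-hydroxy-2-methoxy-3-prenylphenyl)-7-methoxychroman-4-one | COc1cc(O)c2c(c1)OC[C@@](O)(c1ccc(O)c(CC=C(C)C)c1OC)C2=O | target

**Step count**
- Total step count: 12.
- Longest linear sequence: 11 (steps 1–6 and 8–12, from 1).

**Steps most likely to fail**

1. **Step 10.**
   - The 1,2-proton shift of the ylide or enediol may outrun the aldol trapping.
   - An uncatalysed background aldol in the wet medium may erode the face selectivity.
   - A flanking acetal oxygen may capture the carbenoid.
   - The fallback sets out from 15 and comes back at 21, using known chemistry only.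
   - Controlled acid methanolysis (cat. p-TsOH, MeOH, 0 °C) removes one carbonyl-flanked MOM ether. The phenol set free then ties up the ketone in a hydrogen bond, which slows loss of the second. This gives the mono-phenol deoxybenzoin F1.
   - Paraformaldehyde and diethylamine in hot methanol (aminomethylation, elimination, oxa-Michael closure) give the racemic isoflavanone F2.
   - The sodium enolate of F2 (NaHMDS, THF, −78 °C) is hydroxylated with the appropriate enantiomer of (8,8-dimethoxycamphorylsulfonyl)oxaziridine. This is a reagent-controlled Davis oxidation, known on 3-substituted 5-alkoxychroman-4-ones, and gives the (3S)-3-hydroxyisoflavanone bis-MOM ether F3.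
   - The two remaining MOM ethers are removed as in step 11 to give 21.

2. **Step 11.**
   - The acid may protonate the prenyl alkene, with capture by the freed 4'-phenol.
   - It may also ionise the electron-rich tertiary benzylic carbinol, with loss of configuration or a hydride shift towards the isoflavone series.
   - The fallback sets out from 19 and comes back at 20, and it gives up the Brønsted acid altogether.
   - TMSOTf and 2,2'-bipyridyl in MeCN (0 °C → rt) exchange the three aromatic MOM ethers for silyl ethers in a base-buffered medium and cap both alcohols. This gives the pentakis(trimethylsilyl) ether F4.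
   - Et3N·3HF in THF at 0 °C then releases 20.

3. **Step 8.**
   - Proton transfer from the doubly activated CH2 of 10 to the hindered, basic aryllithium may take the place of carbonyl addition.
   - Part of the lithiation may also go to an OMe/OMOM-flanked position.
   - The fallback sets out from 7 (together with aryllithium 13) and comes back at 15.
   - DIBAL-H (toluene, −78 °C, Rochelle salt work-up) reduces 7 to the arylacetaldehyde F5.
   - Anhydrous CeCl3 (THF, −78 °C) transmetalates 13 to the much less basic arylcerium dichloride F6.
   - F6 adds to F5 to give the racemic secondary alcohol F7, and Dess–Martin periodinane (NaHCO3, CH2Cl2) oxidises it to 15.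

**Further compounds**
F1 | step 10 | 1-[2-hydroxy-4-methoxy-6-(methoxymethoxy)phenyl]-2-[2-methoxy-4-(methoxymethoxy)-3-prenylphenyl]ethan-1-one | COCOc1cc(OC)cc(O)c1C(=O)Cc1ccc(OCOC)c(CC=C(C)C)c1OC
F2 | step 10 | rac-7-methoxy-5-(methoxymethoxy)-3-[2-methoxy-4-(methoxymethoxy)-3-prenylphenyl]chroman-4-one | COc1cc(OCOC)c2c(c1)OCC(c1ccc(OCOC)c(CC=C(C)C)c1OC)C2=O
F3 | step 10 | (3S)-3-hydroxy-7-methoxy-5-(methoxymethoxy)-3-[2-methoxy-4-(methoxymethoxy)-3-prenylphenyl]chroman-4-one | COc1cc(OCOC)c2c(c1)OC[C@@](O)(c1ccc(OCOC)c(CC=C(C)C)c1OC)C2=O
F4 | step 11 | pentakis(trimethylsilyl) ether of 20, (S) | C[Si](C)(C)OC[C@@](O[Si](C)(C)C)(c1ccc(O[Si](C)(C)C)c(CC=C(C)C)c1OC)C(=O)c1c(O[Si](C)(C)C)cc(OC)cc1O[Si](C)(C)C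
F5 | step 8 | 2-[2-methoxy-4-(methoxymethoxy)-3-prenylphenyl]acetaldehyde | O=CCc1ccc(OCOC)c(CC=C(C)C)c1OC
F6 | step 8 | [4-methoxy-2,6-bis(methoxymethoxy)phenyl]cerium dichloride | Cl[Ce](Cl)c1c(OCOC)cc(OC)cc1OCOC
F7 | step 8 | rac-1-[4-methoxy-2,6-bis(methoxymethoxy)phenyl]-2-[2-methoxy-4-(methoxymethoxy)-3-prenylphenyl]ethan-1-ol | OC(Cc1ccc(OCOC)c(CC=C(C)C)c1OC)c1c(OCOC)cc(OC)cc1OCOC
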